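**Retrosynthetic overview**

1. Numbering: ring A = C1–C5 and C10 (C3 carbinol, C4 gem-dimethyl), ring B = C5–C10 (C5=C6, C8–CH3 = C12, C9 carries CH3 and C11H2–O). The strategy rests on the alkene carbon C5 belonging to both rings, with C4 on one side and C6–C7 on the other, so that a C5≡C6 alkyne can pass a C4 radical into both rings.
2. Last bonds: the C11–O–aryl ether by SN2 of a C11 triflate with isofraxidin-7-olate, and C8 by C11–OH-directed hydrogenation of a C8 exocyclic methylene.
3. Key disconnection: C4–C5 and C6–C7 in one radical cascade from an acyclic (3S)-epoxy enyne; ring A closes first (6-exo-dig), ring B second (6-endo-trig).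
4. Epoxy enyne: the C5≡C6 alkyne by one-carbon homologation of a C5 aldehyde, the epoxide by asymmetric epoxidation, and the C9–C10 bond with both stereocentres by an enantioselective boron-enolate Ireland–Claisen rearrangement.
5. Starting materials: diethyl malonate, 5-bromo-2-methylpent-2-ene, 2,3-dimethylmaleic anhydride and isofraxidin.

Key step: step 11

Assumption: the (R,R)-bromoborane is taken to give the (2S,3S) acid 11; this sense of induction is not derived here, and if a calibration run on a simple crotyl ester shows the opposite sense, the (S,S)-reagent is used with nothing else changed.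

**Step 1**
Reactants: 1 diethyl malonate; 2 5-bromo-2-methylpent-2-ene
Product: 3 diethyl 2-(4-methylpent-3-en-1-yl)propanedioate
Conditions: NaH, THF–DMF, 0 °C → 60 °C (1 in excess)
Reagents that add atoms: none
Why: Malonic ester alkylation, in which the sodium enolate of 1 (in excess to suppress double alkylation) displaces the primary homoallylic bromide by SN2.

**Step 2**
Reactants: 3 diethyl 2-(4-methylpent-3-en-1-yl)propanedioate
Product: 5 6-methylhept-5-enoic acid, via malonic acid 4 (not isolated)
Conditions: KOH, EtOH–H2O, reflux; HCl to pH 1; then neat, 150 °C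
Reagents that add atoms: potassium hydroxide, [K+].[OH-]
Why: Saponification followed by thermal decarboxylation of the malonic acid (malonic ester synthesis) should leave the monoacid, the trisubstituted alkene being inert to base and to brief heating.

**Step 3**
Reactants: 6 2,3-dimethylmaleic anhydride
Product: 7 (2Z)-2,3-dimethylbut-2-ene-1,4-diol
Conditions: LiAlH4, THF, 0 °C → reflux; aqueous NaOH work-up
Reagents that add atoms: none
Why: Hydride reduction of the cyclic anhydride should give the diol with the Z geometry that the ring of 6 fixes.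

**Step 4**
Reactants: 7 (2Z)-2,3-dimethylbut-2-ene-1,4-diol
Product: 8 (2Z)-4-{[tert-butyl(dimethyl)silyl]oxy}-2,3-dimethylbut-2-en-1-ol
Conditions: NaH (1 equiv), THF, 0 °C; TBSCl (1 equiv), rt
Reagents that add atoms: tert-butyldimethylsilyl chloride (TBSCl), CC(C)(C)[Si](C)(C)Cl
Why: Monosilylation of a symmetrical diol through its monosodium alkoxide (O-silylation), where the two hydroxyls are equivalent and only mono against bis protection has to be controlled.

**Step 5**
Reactants: 5 6-methylhept-5-enoic acid; 8 (2Z)-4-{[tert-butyl(dimethyl)silyl]oxy}-2,3-dimethylbut-2-en-1-ol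
Product: 9 (2Z)-4-{[tert-butyl(dimethyl)silyl]oxy}-2,3-dimethylbut-2-en-1-yl 6-methylhept-5-enoate
Conditions: DCC, DMAP (cat.), CH2Cl2, 0 °C → rt
Reagents that add atoms: none
Why: Steglich esterification joins an unhindered acid and a primary allylic alcohol under neutral conditions that keep the silyl ether and both alkenes.

**Step 6**
Reactants: 9 (2Z)-4-{[tert-butyl(dimethyl)silyl]oxy}-2,3-dimethylbut-2-en-1-yl 6-methylhept-5-enoate
Product: 11 (2S,3S)-3-{[tert-butyl(dimethyl)silyl]oxymethyl}-3,4-dimethyl-2-(4-methylpent-3-en-1-yl)pent-4-enoic acid, via boron enolate 10 (not isolated)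
Conditions: (4R,5R)-2-bromo-4,5-diphenyl-1,3-bis{[3,5-bis(trifluoromethyl)phenyl]sulfonyl}-1,3,2-diazaborolidine (1.2 equiv), Et3N, toluene–hexane, −78 °C; then −20 → 4 °C; aqueous work-up
Reagents that add atoms: none
Why: Enantioselective boron-enolate Ireland–Claisen rearrangement, in which soft enolisation should give the enolate with the side chain trans to O–B, the chiral diazaborolidine selects one of the two enantiomeric chairs, and in that chair the Z alkene (C11H2OSi axial, methyl equatorial at C9) and the enolate geometry (side chain axial at C10) fix the C9/C10 relative configuration while the [3,3] shift forms the C9–C10 bond and the isopropenyl group.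

**Step 7**
Reactants: 11 (2S,3S)-3-{[tert-butyl(dimethyl)silyl]oxymethyl}-3,4-dimethyl-2-(4-methylpent-3-en-1-yl)pent-4-enoic acid
Product: 12 (2S,3S)-3-{[tert-butyl(dimethyl)silyl]oxymethyl}-3,4-dimethyl-2-(4-methylpent-3-en-1-yl)pent-4-en-1-ol
Conditions: LiAlH4, THF, 0 °C → rt
Reagents that add atoms: none
Why: Hydride reduction of the carboxylic acid to the primary alcohol, with the silyl ether and the isolated alkenes inert and no stereocentre touched.

**Step 8**
Reactants: 12 (2S,3S)-3-{[tert-butyl(dimethyl)silyl]oxymethyl}-3,4-dimethyl-2-(4-methylpent-3-en-1-yl)pent-4-en-1-ol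
Product: 13 (2S,3S)-3-{[tert-butyl(dimethyl)silyl]oxymethyl}-3,4-dimethyl-2-(4-methylpent-3-en-1-yl)pent-4-enal
Conditions: Dess–Martin periodinane, CH2Cl2, 0 °C → rt
Reagents that add atoms: none
Why: Dess–Martin oxidation stops at the aldehyde under near-neutral conditions, and the α-carbon C10, flanked by the quaternary C9, should not epimerise.

**Step 9**
Reactants: 13 (2S,3S)-3-{[tert-butyl(dimethyl)silyl]oxymethyl}-3,4-dimethyl-2-(4-methylpent-3-en-1-yl)pent-4-enal
Product: 14 tert-butyl{[(2S,3R)-3-ethynyl-2,7-dimethyl-2-(prop-1-en-2-yl)oct-6-en-1-yl]oxy}dimethylsilane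
Conditions: dimethyl (1-diazo-2-oxopropyl)phosphonate, K2CO3, MeOH, 0 °C → rt
Reagents that add atoms: dimethyl (1-diazo-2-oxopropyl)phosphonate (Ohira–Bestmann reagent), COP(=O)(OC)C(=[N+]=[N-])C(C)=O
Why: Seyferth–Gilbert homologation with the Ohira–Bestmann reagent turns the aldehyde carbon into C5 and adds C6 as the terminal alkyne carbon, and the low temperature and the hindered α-position should limit epimerisation at C10.

**Step 10**
Reactants: 14 tert-butyl{[(2S,3R)-3-ethynyl-2,7-dimethyl-2-(prop-1-en-2-yl)oct-6-en-1-yl]oxy}dimethylsilane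
Product: 15 tert-butyl{[(2S,3R)-5-[(2S)-3,3-dimethyloxiran-2-yl]-3-ethynyl-2-methyl-2-(prop-1-en-2-yl)pentyl]oxy}dimethylsilane (C3 S, C9 S, C10 R in the ring numbering)
Conditions: L-fructose-derived Shi ketone (0.3 equiv), Oxone (2KHSO5·KHSO4·K2SO4), K2CO3, Bu4NHSO4, MeCN–dimethoxymethane–aqueous buffer (pH 10.5), 0 °C
Reagents that add atoms: Oxone (active component potassium peroxymonosulfate), [K+].[O-]S(=O)(=O)OO
Why: Shi asymmetric epoxidation, in which the dioxirane of the L-fructose-derived ketone should give the (3S)-epoxide of the electron-rich trisubstituted alkene (the D-fructose-derived ketone attacks the opposite face of 2-methylalk-2-enes), while the hindered isopropenyl group and the alkyne react much more slowly.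

**Step 11**
Reactants: 15 tert-butyl{[(2S,3R)-5-[(2S)-3,3-dimethyloxiran-2-yl]-3-ethynyl-2-methyl-2-(prop-1-en-2-yl)pentyl]oxy}dimethylsilane
Product: 17 (2S,4aR,5S)-5-{[tert-butyl(dimethyl)silyl]oxymethyl}-1,1,5-trimethyl-6-methylidene-1,2,3,4,4a,5,6,7-octahydronaphthalen-2-ol, via trimethylsilyl ether 16 (not isolated)
Conditions: Cp2TiCl2 (0.2 equiv), Mn dust (8 equiv), Me3SiCl (4 equiv), 2,4,6-collidine (7 equiv), THF (0.02 M), rt; then K2CO3, MeOH, rt
Reagents that add atoms: none
Why: Proposed new method: Cp2TiCl (trivalent titanium) transfers one electron to the epoxide and opens it at the more substituted carbon to a C3 titanium alkoxide and a tertiary C4 radical, which adds to the internal alkyne carbon C5 and closes ring A in the 6-exo-dig mode; the exocyclic C6 vinyl radical then adds to the CH2 terminus C7 of the isopropenyl group and closes ring B in the 6-endo-trig mode, and the tertiary C8 radical is captured by a second Cp2TiCl and loses a β-hydrogen from its methyl group to leave the C8=C12 exocyclic methylene. The closest known reaction types are the Cp2TiCl-mediated cyclisation of epoxypolyenes (6-endo closures ended by the same β-hydride elimination) and the Cp2TiCl-mediated exo-dig cyclisation of epoxy alkynes, including additions of the derived vinyl radicals to alkenes; the relay through an alkyne into a second ring is the part that has not been shown. No stereocentre is created, since C4 becomes a gem-dimethyl carbon, C5, C6 and C8 end as sp2 carbons, and C3, C9 and C10 are carried unchanged from 15. The step needs exo attack at C5 over 7-endo attack at C6, which the five-atom tether and the quaternary C9 next to C10 (Thorpe–Ingold effect) should secure, and attack at C7 over 5-exo attack at C8, which the methyl group on C8 slows and which a homoallyl–cyclopropylcarbinyl rearrangement of any 5-exo radical would correct at low titanium concentration. It also needs the vinyl radical to cyclise faster than it abstracts hydrogen from THF or from C11–H, which the isopropenyl group held on the adjacent quaternary C9 favours, and it needs elimination toward C12 and not toward the allylic C7–H, the usual outcome for tertiary radicals under these conditions. The catalytic protocol keeps Cp2TiCl low to limit premature trapping, and the C3 trimethylsilyl ether it forms is cleaved by K2CO3 in MeOH without loss of the C11 silyl ether.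

**Step 12**
Reactants: 17 (2S,4aR,5S)-5-{[tert-butyl(dimethyl)silyl]oxymethyl}-1,1,5-trimethyl-6-methylidene-1,2,3,4,4a,5,6,7-octahydronaphthalen-2-ol
Product: 18 (2S,4aR,5S)-5-{[tert-butyl(dimethyl)silyl]oxymethyl}-1,1,5-trimethyl-6-methylidene-1,2,3,4,4a,5,6,7-octahydronaphthalen-2-yl acetate
Conditions: Ac2O, DMAP, pyridine, CH2Cl2, rt
Reagents that add atoms: acetic anhydride, CC(=O)OC(C)=O
Why: DMAP-catalysed acetylation masks the hindered secondary C3 alcohol, so that it can neither direct the iridium catalyst to C5=C6 nor be triflated later.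

**Step 13**
Reactants: 18 (2S,4aR,5S)-5-{[tert-butyl(dimethyl)silyl]oxymethyl}-1,1,5-trimethyl-6-methylidene-1,2,3,4,4a,5,6,7-octahydronaphthalen-2-yl acetate
Product: 19 (2S,4aR,5S)-5-(hydroxymethyl)-1,1,5-trimethyl-6-methylidene-1,2,3,4,4a,5,6,7-octahydronaphthalen-2-yl acetate
Conditions: HF·pyridine, pyridine, THF, 0 °C → rt
Reagents that add atoms: none
Why: Fluoride-mediated desilylation under pyridine buffering frees the primary C11 alcohol without touching the acetate or the two alkenes.

**Step 14**
Reactants: 19 (2S,4aR,5S)-5-(hydroxymethyl)-1,1,5-trimethyl-6-methylidene-1,2,3,4,4a,5,6,7-octahydronaphthalen-2-yl acetate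
Product: 20 (2S,4aR,5R,6S)-5-(hydroxymethyl)-1,1,5,6-tetramethyl-1,2,3,4,4a,5,6,7-octahydronaphthalen-2-yl acetate
Conditions: [Ir(cod)(PCy3)(py)]PF6 (5 mol %), H2 (1 atm), CH2Cl2, 0 °C → rt
Reagents that add atoms: none
Why: Hydroxyl-directed homogeneous hydrogenation, in which the cationic iridium catalyst binds the C11 hydroxyl and delivers H2 to C8=C12 from the face of C9 that carries C11, so that H8 ends cis to C11 and the new methyl cis to the C9 methyl (8S), while the hindered trisubstituted C5=C6 next to the quaternary C4 should survive.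

**Step 15**
Reactants: 20 (2S,4aR,5R,6S)-5-(hydroxymethyl)-1,1,5,6-tetramethyl-1,2,3,4,4a,5,6,7-octahydronaphthalen-2-yl acetate
Product: 21 (2S,4aR,5R,6S)-1,1,5,6-tetramethyl-5-({[(trifluoromethyl)sulfonyl]oxy}methyl)-1,2,3,4,4a,5,6,7-octahydronaphthalen-2-yl acetate
Conditions: Tf2O, 2,6-lutidine, CH2Cl2, −78 → −30 °C; used at once
Reagents that add atoms: trifluoromethanesulfonic anhydride, O=S(=O)(OS(=O)(=O)C(F)(F)F)C(F)(F)F
Why: O-Sulfonylation with a hindered pyridine base gives the primary triflate, which has no β-hydrogen (C9 is quaternary) and therefore cannot eliminate.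

**Step 16**
Reactants: 21 (2S,4aR,5R,6S)-1,1,5,6-tetramethyl-5-({[(trifluoromethyl)sulfonyl]oxy}methyl)-1,2,3,4,4a,5,6,7-octahydronaphthalen-2-yl acetate; 22 isofraxidin (7-hydroxy-6,8-dimethoxy-2H-chromen-2-one)
Product: 24 (2S,4aR,5R,6S)-5-{[(6,8-dimethoxy-2-oxo-2H-chromen-7-yl)oxy]methyl}-1,1,5,6-tetramethyl-1,2,3,4,4a,5,6,7-octahydronaphthalen-2-yl acetate, via cesium phenoxide 23 (not isolated)
Conditions: 22, Cs2CO3, DMPU–THF, rt; then 21, rt → 50 °C
Reagents that add atoms: none
Why: Williamson ether synthesis (SN2), in which the cesium phenoxide, with both ortho positions blocked so that only O-alkylation is possible, displaces triflate at the neopentyl-type C11 in a dipolar aprotic medium, the leaving group making up for the hindered carbon.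

**Step 17**
Reactants: 24 (2S,4aR,5R,6S)-5-{[(6,8-dimethoxy-2-oxo-2H-chromen-7-yl)oxy]methyl}-1,1,5,6-tetramethyl-1,2,3,4,4a,5,6,7-octahydronaphthalen-2-yl acetate
Product: 25 7-{[(1R,2S,6S,8aR)-6-hydroxy-1,2,5,5-tetramethyl-1,2,3,5,6,7,8,8a-octahydronaphthalen-1-yl]methoxy}-6,8-dimethoxy-2H-chromen-2-one (CNP0110107.1)
Conditions: K2CO3, MeOH, rt → 40 °C; then 1 M HCl, rt
Reagents that add atoms: none
Why: Base-catalysed transesterification removes the C3 acetate, any coumarin lactone opened to the methyl (Z)-2-hydroxycinnamate recloses on acidification, and the aryl alkyl ether and C5=C6 are inert.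

**Compound list**

1 | diethyl malonate | CCOC(=O)CC(=O)OCC | starting material
2 | 5-bromo-2-methylpent-2-ene | CC(C)=CCCBr | starting material
3 | diethyl 2-(4-methylpent-3-en-1-yl)propanedioate | CCOC(=O)C(CCC=C(C)C)C(=O)OCC | intermediate
4 | 2-(4-methylpent-3-en-1-yl)propanedioic acid (not isolated) | OC(=O)C(CCC=C(C)C)C(O)=O | intermediate
5 | 6-methylhept-5-enoic acid | CC(C)=CCCCC(O)=O | intermediate
6 | 2,3-dimethylmaleic anhydride | CC1=C(C)C(=O)OC1=O | starting material
7 | (2Z)-2,3-dimethylbut-2-ene-1,4-diol | OC/C(C)=C(/C)CO | intermediate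
8 | (2Z)-4-{[tert-butyl(dimethyl)silyl]oxy}-2,3-dimethylbut-2-en-1-ol | OC/C(C)=C(/C)CO[Si](C)(C)C(C)(C)C | intermediate
9 | (2Z)-4-{[tert-butyl(dimethyl)silyl]oxy}-2,3-dimethylbut-2-en-1-yl 6-methylhept-5-enoate | CC(C)=CCCCC(=O)OC/C(C)=C(/C)CO[Si](C)(C)C(C)(C)C | intermediate
10 | boron enolate of 9, side chain trans to O–B, boron carrying the (4R,5R)-4,5-diphenyl-1,3-bis{[3,5-bis(trifluoromethyl)phenyl]sulfonyl}-1,3,2-diazaborolidine ring (not isolated) | CC(C)=CCC/C=C(/OB1N(S(=O)(=O)c2cc(C(F)(F)F)cc(C(F)(F)F)c2)[C@H](c2ccccc2)[C@@H](c2ccccc2)N1S(=O)(=O)c2cc(C(F)(F)F)cc(C(F)(F)F)c2)OC/C(C)=C(/C)CO[Si](C)(C)C(C)(C)C | intermediate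
11 | (2S,3S)-3-{[tert-butyl(dimethyl)silyl]oxymethyl}-3,4-dimethyl-2-(4-methylpent-3-en-1-yl)pent-4-enoic acid | OC(=O)[C@@H](CCC=C(C)C)[C@](C)(CO[Si](C)(C)C(C)(C)C)C(C)=C | intermediate
12 | (2S,3S)-3-{[tert-butyl(dimethyl)silyl]oxymethyl}-3,4-dimethyl-2-(4-methylpent-3-en-1-yl)pent-4-en-1-ol | OC[C@@H](CCC=C(C)C)[C@](C)(CO[Si](C)(C)C(C)(C)C)C(C)=C | intermediate
13 | (2S,3S)-3-{[tert-butyl(dimethyl)silyl]oxymethyl}-3,4-dimethyl-2-(4-methylpent-3-en-1-yl)pent-4-enal | O=C[C@@H](CCC=C(C)C)[C@](C)(CO[Si](C)(C)C(C)(C)C)C(C)=C | intermediate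
14 | tert-butyl{[(2S,3R)-3-ethynyl-2,7-dimethyl-2-(prop-1-en-2-yl)oct-6-en-1-yl]oxy}dimethylsilane | C#C[C@@H](CCC=C(C)C)[C@](C)(CO[Si](C)(C)C(C)(C)C)C(C)=C | intermediate
15 | tert-butyl{[(2S,3R)-5-[(2S)-3,3-dimethyloxiran-2-yl]-3-ethynyl-2-methyl-2-(prop-1-en-2-yl)pentyl]oxy}dimethylsilane (key-step precursor) | C#C[C@@H](CC[C@@H]1OC1(C)C)[C@](C)(CO[Si](C)(C)C(C)(C)C)C(C)=C | intermediate
16 | C3 trimethylsilyl ether of 17 (not isolated) | CC(C)(C)[Si](C)(C)OC[C@@]1(C)[C@@H]2CC[C@H](O[Si](C)(C)C)C(C)(C)C2=CCC1=C | intermediate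
17 | (2S,4aR,5S)-5-{[tert-butyl(dimethyl)silyl]oxymethyl}-1,1,5-trimethyl-6-methylidene-1,2,3,4,4a,5,6,7-octahydronaphthalen-2-ol (key-step product) | CC(C)(C)[Si](C)(C)OC[C@@]1(C)[C@@H]2CC[C@H](O)C(C)(C)C2=CCC1=C | intermediate
18 | (2S,4aR,5S)-5-{[tert-butyl(dimethyl)silyl]oxymethyl}-1,1,5-trimethyl-6-methylidene-1,2,3,4,4a,5,6,7-octahydronaphthalen-2-yl acetate | CC(C)(C)[Si](C)(C)OC[C@@]1(C)[C@@H]2CC[C@H](OC(C)=O)C(C)(C)C2=CCC1=C | intermediate
19 | (2S,4aR,5S)-5-(hydroxymethyl)-1,1,5-trimethyl-6-methylidene-1,2,3,4,4a,5,6,7-octahydronaphthalen-2-yl acetate | OC[C@@]1(C)[C@@H]2CC[C@H](OC(C)=O)C(C)(C)C2=CCC1=C | intermediate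
20 | (2S,4aR,5R,6S)-5-(hydroxymethyl)-1,1,5,6-tetramethyl-1,2,3,4,4a,5,6,7-octahydronaphthalen-2-yl acetate | OC[C@@]1(C)[C@@H]2CC[C@H](OC(C)=O)C(C)(C)C2=CC[C@@H]1C | intermediate
21 | (2S,4aR,5R,6S)-1,1,5,6-tetramethyl-5-({[(trifluoromethyl)sulfonyl]oxy}methyl)-1,2,3,4,4a,5,6,7-octahydronaphthalen-2-yl acetate | O=S(=O)(OC[C@@]1(C)[C@@H]2CC[C@H](OC(C)=O)C(C)(C)C2=CC[C@@H]1C)C(F)(F)F | intermediate
22 | isofraxidin (7-hydroxy-6,8-dimethoxy-2H-chromen-2-one) | COc1cc2ccc(=O)oc2c(OC)c1O | starting material
23 | cesium 6,8-dimethoxy-2-oxo-2H-chromen-7-olate (not isolated) | COc1cc2ccc(=O)oc2c(OC)c1[O-].[Cs+] | intermediate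
24 | (2S,4aR,5R,6S)-5-{[(6,8-dimethoxy-2-oxo-2H-chromen-7-yl)oxy]methyl}-1,1,5,6-tetramethyl-1,2,3,4,4a,5,6,7-octahydronaphthalen-2-yl acetate | COc1cc2ccc(=O)oc2c(OC)c1OC[C@@]1(C)[C@@H]2CC[C@H](OC(C)=O)C(C)(C)C2=CC[C@@H]1C | intermediate
25 | 7-{[(1R,2S,6S,8aR)-6-hydroxy-1,2,5,5-tetramethyl-1,2,3,5,6,7,8,8a-octahydronaphthalen-1-yl]methoxy}-6,8-dimethoxy-2H-chromen-2-one | COc1cc2ccc(=O)oc2c(OC)c1OC[C@@]1(C)[C@@H]2CC[C@H](O)C(C)(C)C2=CC[C@@H]1C | target

**Step count**

Total: 17 steps. Longest linear sequence: 15 steps (steps 1, 2 and 5–17 from diethyl malonate; equally steps 3, 4 and 5–17 from the anhydride).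

**Steps most likely to fail**

1. Step 11 (radical bicyclisation). The vinyl radical may abstract hydrogen from THF, take the C11–H by 1,5-transfer or be trapped by titanium before ring B closes; ring B may close 5-exo; or the final β-hydride loss may go toward C7 and give a conjugated diene. The fallback sets out from 15 and comes back at 20, using a tin hydride chain in a solvent that donates no hydrogen. Opening of the epoxide with LiBr and AcOH in THF should give the tertiary bromide with retention at C3, bromohydrin F1. Acetylation (Ac2O, DMAP, pyridine) gives the bromo acetate F2. Slow addition of Bu3SnH with AIBN to F2 in benzene at 80 °C runs the same two closures as a known tin hydride cascade (alkyl radical exo-dig closure, then vinyl radical closure) and ends by hydrogen transfer to C8, giving the bicyclic silyl ether acetate F3 as a mixture of C8 epimers. The epimers are separated and the 8S epimer is desilylated with HF·pyridine to 20. The price is that C8 is no longer set by the directed hydrogenation.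

2. Step 16 (aryl ether formation). Substitution at the neopentyl-type C11 by a hindered, weakly nucleophilic phenoxide may be too slow, so that attack at sulfur (returning 20) or ionisation with a 1,2-shift takes over. The fallback sets out from 22 and 20 and comes back at 24, forming the aryl–oxygen bond instead of the alkyl–oxygen bond. Tf2O and pyridine convert 22 into isofraxidin triflate F4. Palladium-catalysed triflate-to-bromide exchange (Pd2(dba)3, tBuBrettPhos, KBr) gives 7-bromo-6,8-dimethoxycoumarin F5. Palladium-catalysed C–O cross-coupling of F5 with alcohol 20 ([Pd(C3H5)Cl]2, RockPhos, Cs2CO3, toluene, 90 °C) should then give 24 without any substitution at C11.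

3. Step 6 (enantioselective Claisen rearrangement). With the tetrasubstituted alkene, facial selection by the boron reagent may be poor, the chair preference may erode, the rearrangement may be too slow, or the Lewis-acidic bromoborane may strip the allylic silyl ether. The fallback sets out from 9 and comes back at 15, replacing reagent control in the rearrangement by separation of diastereomers after the reagent-controlled epoxidation. LiN(iPr)2 with Me3SiCl–Et3N in THF (−78 °C → 60 °C) gives the silyl ketene acetal F6 with the same geometry (side chain cis to the allyloxy oxygen), and its Ireland–Claisen rearrangement gives 11 as a racemate with its enantiomer, ent-acid F7. The racemate is carried through steps 7–9 unchanged, which adds the ent-alcohol F8, the ent-aldehyde F9 and the ent-enyne F10. The Shi epoxidation of step 10 then turns the racemic enyne into 15 and its (3S,9R,10S) diastereomer, epoxy enyne F11, which are separated by preparative HPLC. Half of the material is lost.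

**Further compounds**

F1 | step 11 | (3S)-bromohydrin from 15: C4 tertiary bromide, C3 hydroxyl | C#C[C@@H](CC[C@H](O)C(C)(C)Br)[C@](C)(CO[Si](C)(C)C(C)(C)C)C(C)=C
F2 | step 11 | C3 acetate of F1 | C#C[C@@H](CC[C@H](OC(C)=O)C(C)(C)Br)[C@](C)(CO[Si](C)(C)C(C)(C)C)C(C)=C
F3 | step 11 | C11 tert-butyldimethylsilyl ether of 20 as a mixture of C8 epimers (8S epimer carried on) | CC(C)(C)[Si](C)(C)OC[C@@]1(C)[C@@H]2CC[C@H](OC(C)=O)C(C)(C)C2=CCC1C
F4 | step 16 | 6,8-dimethoxy-2-oxo-2H-chromen-7-yl trifluoromethanesulfonate | COc1cc2ccc(=O)oc2c(OC)c1OS(=O)(=O)C(F)(F)F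
F5 | step 16 | 7-bromo-6,8-dimethoxy-2H-chromen-2-one | COc1cc2ccc(=O)oc2c(OC)c1Br
F6 | step 6 | trimethylsilyl ketene acetal of 9, side chain trans to OSi | CC(C)=CCC/C=C(/O[Si](C)(C)C)OC/C(C)=C(/C)CO[Si](C)(C)C(C)(C)C
F7 | step 6 | (2R,3R) enantiomer of acid 11 | OC(=O)[C@H](CCC=C(C)C)[C@@](C)(CO[Si](C)(C)C(C)(C)C)C(C)=C
F8 | step 6 | (2R,3R) enantiomer of alcohol 12 | OC[C@H](CCC=C(C)C)[C@@](C)(CO[Si](C)(C)C(C)(C)C)C(C)=C
F9 | step 6 | (2R,3R) enantiomer of aldehyde 13 | O=C[C@H](CCC=C(C)C)[C@@](C)(CO[Si](C)(C)C(C)(C)C)C(C)=C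
F10 | step 6 | (2R,3S) enantiomer of enyne 14 | C#C[C@H](CCC=C(C)C)[C@@](C)(CO[Si](C)(C)C(C)(C)C)C(C)=C
F11 | step 6 | (3S,9R,10S) diastereomer of epoxy enyne 15 | C#C[C@H](CC[C@@H]1OC1(C)C)[C@@](C)(CO[Si](C)(C)C(C)(C)C)C(C)=C
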